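The readings were computed for substances that don't exist; scatter was added.

If I booked each mole of substrate, the limiting reagent at c(substrate) = 0.14 M against c(reagent) = 0.168 M, Tuesday's flask had a short ledger.

| setting | Tuesday's | Monday's | flask |
|---|---|---|---|
| substrate | 0.14 M | 0.14 M | 0.14 M |
| reagent | 0.168 M | 0.168 M | 0.168 M |
| temperature | 90 °C | 75 °C | 90 °C |
| remark | the very flask that is asked about, followed so far | run made earlier |  |
| time |  |  | 8.0 d |

| run | time / d | target / % | substrate / % |
|---|---|---|---|
| Tuesday's | 1.25 | 39.1 | 2.1 |
| Tuesday's | 2.50 | 36.8 | 1.0 |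
| Tuesday's | 3.00 | 35.4 | 1.1 |
| Tuesday's | 5.00 | 34.1 | 0.5 |
| Tuesday's | 6.00 | 34.3 | 1.2 |
| Tuesday's | 8.00 | 33.2 | 0.4 |
| Monday's | 2.50 | 53.7 | 6.4 |
| Monday's | 5.00 | 51.5 | 0.5 |
| Monday's | 6.00 | 50.2 | 1.7 |
| Monday's | 10.0 | 50.5 | 0.5 |
| Monday's | 12.0 | 46.6 | 0 |
| Monday's | 15.0 | 47.7 | 0 |

(each reading ± 1 percentage point)

- target, in percent of the substrate first charged, at 8.0 d
- which option adds most target ("none" when 2 percentage points or less is all one gets) (ochre / violet / grey / teal / none)
- target present, with what was taken out counted in, in percent of the substrate first charged, after ochre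
- target present, with what was taken out counted in, in percent of the substrate first charged, after teal

- ochre: at 8.0 d raise the temperature by 15 K, then wait 8.0 d
- violet: change nothing and wait 8.0 d more
- grey: at 8.0 d add reagent, 50.0% of the amount charged, then wait 8.0 d
- teal: at 8.0 d take out 90% of the target then present, then wait 8.0 d

- target that was removed still counts
- reactions considered so far: intermediate <-> isomer of the product A; substrate + reagent -> intermediate + released group; target <-> isomer of the product B; intermediate <-> target
- additions bring no volume worth counting

The first entry in Tuesday's flask was substrate: it read 0.4% at 8.00 d, less than the scatter of 1 percentage point, so I booked the charge as reacted. Each mole took one mole of reagent, leaving 16.7% of the reagent's own charge. The next entry was target, flat from 5.00 d on: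

standing share = mean target from 5.00 d on = 33.9%

I carried this standing share, the part of the reacted substrate that stands as target once the reversible steps stop moving (thermodynamic control). The other 66.1% I booked to the intermediate and both isomers, which nobody read.

Monday's flask lay 15 K lower and gave 48.3% from 10.0 d on. I assumed that the odds change by the same factor for ochre's rise:

odds: 0.933 on Monday, 0.512 on Tuesday, 0.281 after ochre
ochre: share = 21.9%

For teal I let the remainder resettle, since Tuesday's flat stretch began sooner than the 8.0 d allowed:

taken out = 30.5%
target back = 23.5%
teal total = 54.0%, a gain of 20 points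

My answers were 33.9% now, 21.9% for ochre and teal as best, with 54.0%. Tuesday's flat target offered violet nothing, and grey's reagent would meet a charge I had already booked as reacted.

The forecast gave 33.5%, teal as best, 23% for ochre and 50% for teal, lower than my teal figure. It noted: “This assumes the isomers really do feed back and no hidden drain exists.”

The flask gave 33.6%, with teal best at 20 points; teal reached 53.6%, ochre 23.1%, and violet changed target by −0.041 points.

    intermediate ⇌ isomer of the product A (K = 3.60, k = 1.18 × 10⁻⁴ /s, Ea = 124 kJ/mol, ΔH = 14.0 kJ/mol)
    substrate + reagent → intermediate + released group (k = 5.63 × 10⁻⁴ /M/s, Ea = 74.0 kJ/mol)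
    target ⇌ isomer of the product B (K = 1.16, k = 6.98 × 10⁻⁶ /s, Ea = 111 kJ/mol, ΔH = 45.0 kJ/mol)
    intermediate ⇌ target (K = 5.60, k = 3.10 × 10⁻⁴ /s, Ea = 114 kJ/mol, ΔH = −20.0 kJ/mol)
    (constants at 90 °C)

In this flask, the slowest mode of the whole flask as it stands at 8.00 d has a half-life of 0.885 d, short against 8.0 d, and target still stands at 33.5% after 80.0 d, which is what a standing share of 33.9% describes. In the neighbour charged with 0.10 M of reagent, reagent ran out first with 0% left, so the ledger books 71.4% of the substrate as reacted, the share turns that into 24.2%, and that neighbour holds 24.0% of target.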